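The seven-membered ring is divided into a three-carbon unit C5–C6–C7 (C6 oxygenated) and the diene C8–C9–C10–C1, linked through C2–C3–C4 of the future cyclopentane. One intramolecular (4+3) cycloaddition of an enantioenriched epoxy enol silane, triggered by a silyl triflate, forms C1–C5 and C7–C8, closes both rings and sets C5, the quaternary C1 and C8 from the epoxide configuration and the (E,E)-diene geometry. The step exploits the 1,3-dioxygenation C4–O/C6–O around the ring-fusion CH (C5): the epoxide oxygen becomes O4 and the enol silane becomes the C6 ketone. The precursor is an acyclic trans-epoxy methyl ketone enol silane carrying a 3-methylhepta-3,5-dienyl chain.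

Key step: step 7

Remark: the target is taken exactly as the given SMILES, i.e. 6α-angeloyloxy-8α,9α-epoxy-trans-daucane-4β,10α-diol; daucane locants are used for all bicyclic compounds (C1 methyl-bearing ring-fusion carbon, C4 isopropyl carbinol carbon, C5 ring-fusion CH, C6 ester carbon, C8 methyl-bearing carbon, C10 carbinol CH) and α is the face of H-5.

Step 1
Reactants: 1 (E)-crotonaldehyde; 2 isopropenylmagnesium bromide
Product: 3 (E)-2-methylhexa-1,4-dien-3-ol (racemic)
Conditions: THF, −78 °C to 0 °C; aq. NH4Cl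
Reagents that add atoms: none
Why: Grignard 1,2-addition of a vinylic organomagnesium reagent to an enal should give the bis-allylic alcohol, whose racemic carbinol centre is consumed in step 2.

Step 2
Reactants: 3 (E)-2-methylhexa-1,4-dien-3-ol; 4 triethyl orthoacetate
Product: 6 ethyl (4E,6E)-4-methylocta-4,6-dienoate, via mixed ketene acetal 5 (not isolated)
Conditions: EtCO2H (cat.), neat 4, 140 °C, EtOH distilled off
Reagents that add atoms: none
Why: Johnson–Claisen rearrangement through the unsubstituted isopropenyl terminus in a chair transition state with the propenyl group equatorial should give the E trisubstituted alkene and leave the E propenyl unit unchanged.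

Step 3
Reactants: 6 ethyl (4E,6E)-4-methylocta-4,6-dienoate
Product: 7 (4E,6E)-4-methylocta-4,6-dienal
Conditions: i-Bu2AlH (1.05 equiv), CH2Cl2, −78 °C; MeOH, aq. potassium sodium tartrate (KNaC4H4O6)
Reagents that add atoms: none
Why: partial reduction of the ester by i-Bu2AlH stops at the aluminium hemiacetal at −78 °C and should release the aldehyde on work-up.

Step 4
Reactants: 7 (4E,6E)-4-methylocta-4,6-dienal; 8 1-(triphenylphosphoranylidene)propan-2-one
Product: 9 (3E,7E,9E)-7-methylundeca-3,7,9-trien-2-one
Conditions: CH2Cl2, 40 °C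
Reagents that add atoms: none
Why: Wittig olefination with a stabilized acyl ylide should give the E enone.

Step 5
Reactants: 9 (3E,7E,9E)-7-methylundeca-3,7,9-trien-2-one
Product: 10 1-[(2S,3R)-3-[(3E,5E)-3-methylhepta-3,5-dien-1-yl]oxiran-2-yl]ethan-1-one
Conditions: La(OiPr)3 (5 mol %), (R)-BINOL, Ph3As=O, t-BuOOH, 4 Å molecular sieves, THF, rt
Reagents that add atoms: tert-butyl hydroperoxide, CC(C)(C)OO
Why: catalytic asymmetric nucleophilic (Weitz–Scheffer-type) epoxidation of an (E)-alkyl enone with a lanthanum–BINOL–arsine oxide catalyst should give the trans-epoxide, the enone face being chosen by the ligand (the BINOL antipode that gives the (2S,3R)-oxirane is used, expected to be (R) by analogy with other (E)-enones), while the electron-rich diene is inert to the nucleophilic oxidant.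

Step 6
Reactants: 10 1-[(2S,3R)-3-[(3E,5E)-3-methylhepta-3,5-dien-1-yl]oxiran-2-yl]ethan-1-one
Product: 11 triethyl({1-[(2S,3R)-3-[(3E,5E)-3-methylhepta-3,5-dien-1-yl]oxiran-2-yl]ethenyl}oxy)silane
Conditions: Et3SiOTf (1.2 equiv), Et3N, CH2Cl2, −78 °C
Reagents that add atoms: triethylsilyl trifluoromethanesulfonate, CC[Si](CC)(CC)OS(=O)(=O)C(F)(F)F
Why: soft enolisation and O-silylation of the methyl ketone can only occur on the CH3 side (the other α-carbon is the oxirane CH), so the enol silane should form without touching a stereocentre.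

Step 7
Reactants: 11 triethyl({1-[(2S,3R)-3-[(3E,5E)-3-methylhepta-3,5-dien-1-yl]oxiran-2-yl]ethenyl}oxy)silane
Product: 12 4α-(triethylsilyloxy)-1β,8α-dimethyl-5α-H-trans-bicyclo[5.3.0]dec-9-en-6-one (daucane locants)
Conditions: Et3SiOTf (10 mol %), CH2Cl2, −78 °C; aq. NaHCO3
Reagents that add atoms: none
Why: Silylation of the epoxide oxygen lets the diene terminus C1 attack the epoxide carbon C5 anti to the breaking C5–O bond while the developing 2-silyloxyallyl cation is captured at C7 by the other diene terminus C8, after which the silyl group on the C6 oxocarbenium oxygen passes to the next epoxide, so the triflate is catalytic and O4 emerges as its triethylsilyl ether. The closest known reaction type is the silyl-triflate-catalysed intramolecular (4+3) cycloaddition of epoxy enol silanes with tethered dienes, a concerted but asynchronous oxyallyl-type cycloaddition. The five-membered ring closes by attack of C1 on C5 (exo with respect to the C1=C10 bond, both epoxide carbons ending inside the new ring) and the seven-membered ring closes in the same event by C7–C8 bonding across the s-cis diene, i.e. a type-1 (4+3) through a three-atom tether. C5 is set by inversion at the epoxide carbon (stereospecific, so the epoxide ee is carried over), C4 keeps its epoxide configuration, C8 follows suprafacially from the E propenyl terminus (8-methyl cis to C2), and the quaternary C1 is set by the diene face, the extended arrangement giving the trans ring fusion. The step needs (a) C1 rather than C10 to bond to C5, secured by the three-atom tether and by the fact that only this mode produces an allyl cation, and (b) the extended rather than the compact orientation, expected because the trans-epoxide holds C3 on the C5–H side so that the tether lies outside the diene while the bulky C6–OSiEt3 group points away from it; the compact mode would give the cis-fused diastereomer and is the main risk.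

Step 8
Reactants: 12 4α-(triethylsilyloxy)-1β,8α-dimethyl-5α-H-trans-bicyclo[5.3.0]dec-9-en-6-one
Product: 13 4α-(triethylsilyloxy)-1β,8α-dimethyl-5α-H-trans-bicyclo[5.3.0]dec-9-en-6α-ol
Conditions: Li, NH3 (l), THF, t-BuOH, −78 °C; NH4Cl
Reagents that add atoms: none
Why: dissolving-metal reduction of the ketone under thermodynamic control should give the equatorial 6α-alcohol, cis to H-5 and free of the 1,3-diaxial contact with the angular methyl that the 6β-epimer would suffer (a hydride reagent attacking the open α-face would be expected to give the 6β-ol).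

Step 9
Reactants: 13 4α-(triethylsilyloxy)-1β,8α-dimethyl-5α-H-trans-bicyclo[5.3.0]dec-9-en-6α-ol; 14 angelic acid
Product: 16 4α-(triethylsilyloxy)-1β,8α-dimethyl-5α-H-trans-bicyclo[5.3.0]dec-9-en-6α-yl angelate, via mixed anhydride 15 (not isolated)
Conditions: 14, 2,4,6-trichlorobenzoyl chloride, Et3N, toluene, rt; then 13, toluene, 80 °C
Reagents that add atoms: none
Why: Yamaguchi-type esterification through the 2,4,6-trichlorobenzoic mixed anhydride, run without a nucleophilic catalyst, should acylate the only free hydroxyl while keeping the Z geometry of the acyl unit.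

Step 10
Reactants: 16 4α-(triethylsilyloxy)-1β,8α-dimethyl-5α-H-trans-bicyclo[5.3.0]dec-9-en-6α-yl angelate
Product: 17 4α-hydroxy-1β,8α-dimethyl-5α-H-trans-bicyclo[5.3.0]dec-9-en-6α-yl angelate
Conditions: HF·pyridine, pyridine, THF, 0 °C to rt
Reagents that add atoms: none
Why: fluoride-mediated cleavage of the secondary triethylsilyl ether should free the C4 hydroxyl without touching the ester.

Step 11
Reactants: 17 4α-hydroxy-1β,8α-dimethyl-5α-H-trans-bicyclo[5.3.0]dec-9-en-6α-yl angelate
Product: 18 1β,8α-dimethyl-4-oxo-5α-H-trans-bicyclo[5.3.0]dec-9-en-6α-yl angelate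
Conditions: Dess–Martin periodinane, NaHCO3, CH2Cl2, 0 °C to rt
Reagents that add atoms: none
Why: Dess–Martin oxidation under buffered, non-basic conditions should give the cyclopentanone without β-elimination of the angelate or epimerisation at C5.

Step 12
Reactants: 18 1β,8α-dimethyl-4-oxo-5α-H-trans-bicyclo[5.3.0]dec-9-en-6α-yl angelate; 19 isopropylmagnesium chloride
Product: 20 6α-angeloyloxy-8β-H-trans-dauc-9-en-4β-ol
Conditions: 19 (3 equiv), CeCl3 (3 equiv, dried), THF, −78 °C; aq. NH4Cl
Reagents that add atoms: none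
Why: organocerium 1,2-addition (low basicity, ketone faster than the hindered conjugated ester) should occur on the α-face, the side of H-5, anti to the pseudoaxial angular methyl and to the C6 branch on C5, giving the 4β-hydroxy-4α-isopropyl carbinol.

Step 13
Reactants: 20 6α-angeloyloxy-8β-H-trans-dauc-9-en-4β-ol
Product: 21 6α-angeloyloxy-9α,10α-epoxy-8β-H-trans-daucan-4β-ol
Conditions: mCPBA, NaHCO3, CH2Cl2, 0 °C
Reagents that add atoms: 3-chloroperoxybenzoic acid, O=C(OO)c1cccc(Cl)c1
Why: Prilezhaev epoxidation should take place only at the electron-rich C9=C10 bond (the angelate alkene is deactivated) and from the α-face, anti to the pseudoaxial angular methyl, the C8 methyl being pseudoequatorial.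

Step 14
Reactants: 21 6α-angeloyloxy-9α,10α-epoxy-8β-H-trans-daucan-4β-ol
Product: 24 6α-angeloyloxy-trans-dauc-8-ene-4β,10α-diol, via hydroxy selenide 22 (not isolated), via selenoxide 23 (not isolated)
Conditions: (PhSe)2, NaBH4, EtOH, rt; then 21, 60 °C; then THF, 30 % H2O2, 0 °C to rt
Reagents that add atoms: none
Why: benzeneselenolate should open the epoxide by SN2 attack at C9 (C10 is neopentyl) from the β-face, and the selenoxide formed with H2O2 should undergo syn-elimination with the β-hydrogen at C8, away from the carbinol carbon, which moves the alkene to C8=C9 and leaves the 10α-hydroxyl (epoxide to allylic alcohol transposition by selenoxide elimination).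

Step 15
Reactants: 24 6α-angeloyloxy-trans-dauc-8-ene-4β,10α-diol
Product: 25 6α-angeloyloxy-8α,9α-epoxy-trans-daucane-4β,10α-diol
Conditions: VO(acac)2 (5 mol %), t-BuOOH, CH2Cl2, 0 °C to rt
Reagents that add atoms: tert-butyl hydroperoxide, CC(C)(C)OO
Why: vanadium-catalysed hydroxyl-directed epoxidation of the cyclic allylic alcohol should deliver oxygen to C8=C9 syn to the 10α-hydroxyl (8α,9α-epoxide) and leave the electron-poor angelate alkene untouched.

Compound list
1 | (E)-crotonaldehyde | C/C=C/C=O | starting material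
2 | isopropenylmagnesium bromide | CC(=C)[Mg]Br | starting material
3 | (E)-2-methylhexa-1,4-dien-3-ol (racemic) | C/C=C/C(O)C(C)=C | intermediate
4 | triethyl orthoacetate | CCOC(C)(OCC)OCC | starting material
5 | mixed ketene acetal, 1-ethoxyvinyl ether of 3 (not isolated) | C=C(OCC)OC(/C=C/C)C(C)=C | intermediate
6 | ethyl (4E,6E)-4-methylocta-4,6-dienoate | CCOC(=O)CC/C(C)=C/C=C/C | intermediate
7 | (4E,6E)-4-methylocta-4,6-dienal | O=CCC/C(C)=C/C=C/C | intermediate
8 | 1-(triphenylphosphoranylidene)propan-2-one | CC(=O)C=P(c1ccccc1)(c1ccccc1)c1ccccc1 | starting material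
9 | (3E,7E,9E)-7-methylundeca-3,7,9-trien-2-one | CC(=O)/C=C/CC/C(C)=C/C=C/C | intermediate
10 | 1-[(2S,3R)-3-[(3E,5E)-3-methylhepta-3,5-dien-1-yl]oxiran-2-yl]ethan-1-one | CC(=O)[C@H]1O[C@@H]1CC/C(C)=C/C=C/C | intermediate
11 | triethyl({1-[(2S,3R)-3-[(3E,5E)-3-methylhepta-3,5-dien-1-yl]oxiran-2-yl]ethenyl}oxy)silane | C=C(O[Si](CC)(CC)CC)[C@H]1O[C@@H]1CC/C(C)=C/C=C/C | intermediate
12 | 4α-(triethylsilyloxy)-1β,8α-dimethyl-5α-H-trans-bicyclo[5.3.0]dec-9-en-6-one (daucane locants) | CC[Si](CC)(CC)O[C@@H]1CC[C@]2(C)C=C[C@H](C)CC(=O)[C@@H]12 | intermediate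
13 | 4α-(triethylsilyloxy)-1β,8α-dimethyl-5α-H-trans-bicyclo[5.3.0]dec-9-en-6α-ol | CC[Si](CC)(CC)O[C@@H]1CC[C@]2(C)C=C[C@H](C)C[C@H](O)[C@@H]12 | intermediate
14 | angelic acid, (Z)-2-methylbut-2-enoic acid | C/C=C(/C)C(=O)O | starting material
15 | angelic 2,4,6-trichlorobenzoic anhydride (not isolated) | C/C=C(/C)C(=O)OC(=O)c1c(Cl)cc(Cl)cc1Cl | intermediate
16 | 4α-(triethylsilyloxy)-1β,8α-dimethyl-5α-H-trans-bicyclo[5.3.0]dec-9-en-6α-yl angelate | C/C=C(/C)C(=O)O[C@H]1C[C@@H](C)C=C[C@@]2(C)CC[C@@H](O[Si](CC)(CC)CC)[C@H]12 | intermediate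
17 | 4α-hydroxy-1β,8α-dimethyl-5α-H-trans-bicyclo[5.3.0]dec-9-en-6α-yl angelate | C/C=C(/C)C(=O)O[C@H]1C[C@@H](C)C=C[C@@]2(C)CC[C@@H](O)[C@H]12 | intermediate
18 | 1β,8α-dimethyl-4-oxo-5α-H-trans-bicyclo[5.3.0]dec-9-en-6α-yl angelate | C/C=C(/C)C(=O)O[C@H]1C[C@@H](C)C=C[C@@]2(C)CCC(=O)[C@H]12 | intermediate
19 | isopropylmagnesium chloride | CC(C)[Mg]Cl | starting material
20 | 6α-angeloyloxy-8β-H-trans-dauc-9-en-4β-ol | C/C=C(/C)C(=O)O[C@H]1C[C@@H](C)C=C[C@@]2(C)CC[C@@](O)(C(C)C)[C@H]12 | intermediate
21 | 6α-angeloyloxy-9α,10α-epoxy-8β-H-trans-daucan-4β-ol | C/C=C(/C)C(=O)O[C@H]1C[C@@H](C)[C@H]2O[C@H]2[C@@]2(C)CC[C@@](O)(C(C)C)[C@H]12 | intermediate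
22 | 6α-angeloyloxy-9β-(phenylselanyl)-8β-H-trans-daucane-4β,10α-diol (not isolated) | C/C=C(/C)C(=O)O[C@H]1C[C@@H](C)[C@H]([Se]c3ccccc3)[C@@H](O)[C@@]2(C)CC[C@@](O)(C(C)C)[C@H]12 | intermediate
23 | selenoxide of 22 (not isolated) | C/C=C(/C)C(=O)O[C@H]1C[C@@H](C)[C@H]([Se](=O)c3ccccc3)[C@@H](O)[C@@]2(C)CC[C@@](O)(C(C)C)[C@H]12 | intermediate
24 | 6α-angeloyloxy-trans-dauc-8-ene-4β,10α-diol | C/C=C(/C)C(=O)O[C@H]1CC(C)=C[C@@H](O)[C@@]2(C)CC[C@@](O)(C(C)C)[C@H]12 | intermediate
25 | 6α-angeloyloxy-8α,9α-epoxy-trans-daucane-4β,10α-diol | C/C=C(/C)C(=O)O[C@H]1C[C@@]2(C)O[C@H]2[C@@H](O)[C@@]2(C)CC[C@@](O)(C(C)C)[C@H]12 | target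

Total step count: 15. Longest linear sequence: 15 steps (1 to 25).

Steps most likely to fail

Step 7. The cycloaddition may run through the compact orientation and give the cis ring fusion, or the silylated epoxide may ionise and be diverted (six-membered closure through C10, elimination) before the second bond forms. The fallback sets out from ester 6 and comes back at ketone 18. Ester 6 would be converted with MeNH(OMe)·HCl and i-PrMgCl into the Weinreb amide F1, and allylmagnesium bromide would give the β,γ-unsaturated ketone F2. Diazo transfer with 4-acetamidobenzenesulfonyl azide and DBU would give the vinyl diazo ketone F3. A chiral dirhodium tetracarboxylate, Rh2(S-PTAD)4 or its antipode, would then cyclopropanate the C1=C10 bond intramolecularly to the cis-divinylcyclopropane F4, which on warming to 80 °C would undergo the divinylcyclopropane (Cope) rearrangement to the dienone F5. This makes the same two bonds, C1–C5 and C7–C8, in one pot, with C1 and C8 set stereospecifically and C5 left trigonal. Conjugate borylation (CuCl, NaOt-Bu, a bisphosphine, B2pin2, MeOH) would give the β-boryl ketone F6, and NaBO3·4H2O oxidation would give the β-hydroxy ketone F7. The ring fusion would then be set by protonation at C5 and would have to be checked. Esterification of F7 as in step 9 returns to 18.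

Step 12. Deprotonation at C5 with β-elimination of the angelate, reduction by β-hydride transfer, or attack at the ester may compete with addition to the ketone. The fallback sets out from alcohol 13 and comes back at 20. Silylation of 13 with t-BuMe2SiOTf and 2,6-lutidine would give the bis-silyl ether F8, and selective methanolysis of the triethylsilyl ether (pyridinium p-toluenesulfonate, MeOH) would give the alcohol F9. Dess–Martin oxidation would give the ketone F10, which carries no ester and no good β-leaving group. Addition of 19 with CeCl3 would give the tertiary carbinol F11, and Bu4NF would give the diol F12. Esterification of the only secondary hydroxyl of F12 under the conditions of step 9 gives 20.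

Step 9. Acylation of the hindered C6 hydroxyl may be slow, and the acyl unit may isomerise from Z to E (tiglate) under forcing conditions. The fallback sets out from 13 and comes back at 16. Alcohol 13 would be esterified (dicyclohexylcarbodiimide, 4-dimethylaminopyridine) with 2-[bis(2,2,2-trifluoroethoxy)phosphoryl]propanoic acid to the phosphonopropionate F13. A Still–Gennari olefination of F13 with acetaldehyde (KN(SiMe3)2, 18-crown-6, THF, −78 °C) would then build the Z alkene of the angelate in place and give 16.

Further compounds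
F1 | step 7 | (4E,6E)-N-methoxy-N,4-dimethylocta-4,6-dienamide | CON(C)C(=O)CC/C(C)=C/C=C/C
F2 | step 7 | (6E,8E)-6-methyldeca-1,6,8-trien-4-one | C=CCC(=O)CC/C(C)=C/C=C/C
F3 | step 7 | (6E,8E)-3-diazo-6-methyldeca-1,6,8-trien-4-one | C=CC(=[N+]=[N-])C(=O)CC/C(C)=C/C=C/C
F4 | step 7 | 1-ethenyl-5-methyl-6-exo-[(E)-prop-1-enyl]bicyclo[3.1.0]hexan-2-one (cis-divinylcyclopropane, not isolated) | O=C1CC[C@]2(C)[C@@H](/C=C/C)[C@]12C=C
F5 | step 7 | 1β,8α-dimethylbicyclo[5.3.0]deca-5,9-dien-4-one (daucane locants) | O=C1CC[C@]2(C)C=C[C@H](C)CC=C12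
F6 | step 7 | 6α-(pinacolboryl)-1β,8α-dimethyl-5α-H-trans-bicyclo[5.3.0]dec-9-en-4-one (not isolated) | O=C1CC[C@]2(C)C=C[C@H](C)C[C@H](B3OC(C)(C)C(C)(C)O3)[C@@H]12
F7 | step 7 | 6α-hydroxy-1β,8α-dimethyl-5α-H-trans-bicyclo[5.3.0]dec-9-en-4-one | O=C1CC[C@]2(C)C=C[C@H](C)C[C@H](O)[C@@H]12
F8 | step 12 | 6α-(tert-butyldimethylsilyloxy)-4α-(triethylsilyloxy)-1β,8α-dimethyl-5α-H-trans-bicyclo[5.3.0]dec-9-ene | CC[Si](CC)(CC)O[C@@H]1CC[C@]2(C)C=C[C@H](C)C[C@H](O[Si](C)(C)C(C)(C)C)[C@@H]12
F9 | step 12 | 6α-(tert-butyldimethylsilyloxy)-1β,8α-dimethyl-5α-H-trans-bicyclo[5.3.0]dec-9-en-4α-ol | O[C@@H]1CC[C@]2(C)C=C[C@H](C)C[C@H](O[Si](C)(C)C(C)(C)C)[C@@H]12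
F10 | step 12 | 6α-(tert-butyldimethylsilyloxy)-1β,8α-dimethyl-5α-H-trans-bicyclo[5.3.0]dec-9-en-4-one | O=C1CC[C@]2(C)C=C[C@H](C)C[C@H](O[Si](C)(C)C(C)(C)C)[C@@H]12
F11 | step 12 | 6α-(tert-butyldimethylsilyloxy)-8β-H-trans-dauc-9-en-4β-ol | CC(C)[C@]1(O)CC[C@]2(C)C=C[C@H](C)C[C@H](O[Si](C)(C)C(C)(C)C)[C@@H]12
F12 | step 12 | 8β-H-trans-dauc-9-ene-4β,6α-diol | CC(C)[C@]1(O)CC[C@]2(C)C=C[C@H](C)C[C@H](O)[C@@H]12
F13 | step 9 | 2-[bis(2,2,2-trifluoroethoxy)phosphoryl]propanoate of 13 (mixture at the phosphonate carbon) | CC(C(=O)O[C@H]1C[C@@H](C)C=C[C@@]2(C)CC[C@@H](O[Si](CC)(CC)CC)[C@H]12)P(=O)(OCC(F)(F)F)OCC(F)(F)F
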